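**Retrosynthetic overview**
- Target 20 ⇐ silyl ether 19 ⇐ dienoate 17 (Rh-catalysed 1,4-addition of an isopropenylboron reagent sets C4) ⇐ ketone 15 (methyl addition to the convex face sets C18).
- 15 ⇐ enone diester 7 + ynoate ester 11 in one pot (Michael / Michael / aldol / lactonisation). Ring C (cyclopentane) comes in with 11; then ring B (bridging γ-lactone), ring A (cyclohexene) and ring D (spiro-γ-lactone) close in that order.
- Key disconnection: the allylic C16–O15 bond of 11, made by enantioselective Pd-catalysed allylic acyloxylation of racemic carbonate 9 with propiolic acid. C16 is the only ring stereocentre set by a catalyst; the O15 tether relays it to C12, C22, C21 and C23.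
- 7 ⇐ L-malic acid acetonide 1 (supplies C23, C28 with O29, C27, C25) + vinylmagnesium bromide + methyl but-3-enoate (cross-metathesis).

Assumption: atoms are labelled C1–O29 in the order they stand in the target SMILES (ring stereocentres C12, C16, C18, C21, C22, C23; spirolactone carbinol C28; side-chain centre C4), and racemic 4-hydroxycyclopent-2-en-1-one 8 and L-malic acid acetonide 1 are taken as bought.

**Step 1**
Reactants: 1 (S)-2-(2,2-dimethyl-5-oxo-1,3-dioxolan-4-yl)acetic acid
Product: 2 methyl 2-[(4S)-2,2-dimethyl-5-oxo-1,3-dioxolan-4-yl]acetate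
Conditions: MeI, KHCO3, DMF, 23 °C
Reagents that add atoms: iodomethane, CI
Why: Carboxylate O-alkylation under bicarbonate leaves the base-sensitive dioxolanone and the C28 stereocentre untouched.

**Step 2**
Reactants: 2 methyl 2-[(4S)-2,2-dimethyl-5-oxo-1,3-dioxolan-4-yl]acetate; 3 vinylmagnesium bromide
Product: 4 methyl (3S)-3-hydroxy-4-oxohex-5-enoate
Conditions: 3 (1.05 equiv), THF, −78 °C; aq. NH4Cl, −78 → 0 °C
Reagents that add atoms: none
Why: Grignard acyl substitution at the activated dioxolanone carbonyl (more electrophilic than the methyl ester) gives a magnesium-chelated tetrahedral adduct that holds at −78 °C and releases the vinyl ketone and acetone only on quench, with C28 unchanged.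

**Step 3**
Reactants: 4 methyl (3S)-3-hydroxy-4-oxohex-5-enoate
Product: 5 methyl (3S)-3-[(tert-butyldimethylsilyl)oxy]-4-oxohex-5-enoate
Conditions: TBSOTf, 2,6-lutidine, CH2Cl2, −78 °C
Reagents that add atoms: tert-butyldimethylsilyl trifluoromethanesulfonate, CC(C)(C)[Si](C)(C)OS(=O)(=O)C(F)(F)F
Why: Silylation with a silyl triflate and a hindered, non-nucleophilic pyridine protects O29 without conjugate addition to the vinyl ketone.

**Step 4**
Reactants: 5 methyl (3S)-3-[(tert-butyldimethylsilyl)oxy]-4-oxohex-5-enoate; 6 methyl but-3-enoate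
Product: 7 dimethyl (3E,6S)-6-[(tert-butyldimethylsilyl)oxy]-5-oxooct-3-enedioate
Conditions: second-generation Hoveyda–Grubbs catalyst (5 mol%), 6 (3 equiv), 1,4-benzoquinone (10 mol%), CH2Cl2, 40 °C
Reagents that add atoms: none
Why: Olefin cross-metathesis of an electron-poor vinyl ketone with a terminal alkene is E-selective and ethene loss drives it, while benzoquinone suppresses isomerisation of the butenoate.

**Step 5**
Reactants: 8 rac-4-hydroxycyclopent-2-en-1-one
Product: 9 rac-tert-butyl (4-oxocyclopent-2-en-1-yl) carbonate
Conditions: Boc2O, Et3N, CH2Cl2, 0 → 23 °C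
Reagents that add atoms: di-tert-butyl dicarbonate, CC(C)(C)OC(=O)OC(=O)OC(C)(C)C
Why: O-acylation to the allylic carbonate gives an ionisable leaving group, and the material can stay racemic because the next step is meant to be stereoconvergent.

**Step 6**
Reactants: 9 rac-tert-butyl (4-oxocyclopent-2-en-1-yl) carbonate; 10 prop-2-ynoic acid
Product: 11 (1R)-4-oxocyclopent-2-en-1-yl prop-2-ynoate
Conditions: Pd2(dba)3·CHCl3 (2.5 mol%), (S,S)-DACH-phenyl Trost ligand (7.5 mol%), Bu4NCl (10 mol%), 10 added over 6 h, CH2Cl2, 0 °C
Reagents that add atoms: none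
Why: Proposed new method: a dynamic kinetic asymmetric Tsuji–Trost C–O coupling in which zerovalent palladium ionises both enantiomers of 9 (CO2 and tert-butoxide leave, the latter deprotonating 10), the two diastereomeric π-allylpalladium cations interconvert through the oxygen-bound palladium dienolate faster than the slowly fed carboxylate attacks, and the ligand pocket directs attack to C16 on one face to give the 16R ester (ligand antipode to be confirmed against the fallback sample); the closest known reaction type is the palladium/Trost-ligand kinetic resolution of this carbonate class with O-nucleophiles (≤50% yield) and the dynamic variant known for γ-acyloxybutenolides.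

**Step 7**
Reactants: 7 dimethyl (3E,6S)-6-[(tert-butyldimethylsilyl)oxy]-5-oxooct-3-enedioate; 11 (1R)-4-oxocyclopent-2-en-1-yl prop-2-ynoate
Product: 15 spiro-bis-lactone ketone (rings A to D closed), via acyclic Michael adduct 12 (not isolated), via bicyclic lactone 13 (not isolated), via tricyclic aldol 14 (not isolated)
Conditions: (i) DBU (0.2 equiv), CH2Cl2, −20 °C; (ii) MgBr2·OEt2 (1.5 equiv), iPr2NEt (1.5 equiv), −20 → 23 °C; AcOH
Reagents that add atoms: none
Why: DBU removes the doubly activated C5–H of 7 (a Hagemann-ester-type vinylogous β-keto ester) and the dienolate adds through C10 to the ynoate (Michael addition) to give 12, whose more acidic C10–H is removed again so that the magnesium-bound trienolate attacks C22 through C12 (5-exo-trig Michael addition, necessarily on the face of the C16–O15 bond, so ring B is cis-fused), the resulting C18 enolate closes ring A onto the C23 ketone on the same concave face (intramolecular aldol through a magnesium-bridged chair that keeps O24 next to the enolate oxygen and turns the bulky C28 arm outwards, setting C21 and C23), C12 equilibrates to the only epimer that can cyclise, and the C23 alkoxide lactonises onto the C25 ester to close ring D.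

**Step 8**
Reactants: 15 spiro-bis-lactone ketone; 16 methylmagnesium bromide
Product: 17 C18 tertiary alcohol
Conditions: CeCl3 (2.0 equiv), 16 (1.8 equiv), THF, −78 °C; aq. NH4Cl
Reagents that add atoms: none
Why: Imamoto organocerium 1,2-addition is non-basic and ketone-selective over the lactones and the enoate, and the methyl group enters from the convex face of the bowl (the face of H16, H21 and H22), which places Me19 syn to H21 and O20 syn to C23 as in the target.

**Step 9**
Reactants: 17 C18 tertiary alcohol; 18 4,4,5,5-tetramethyl-2-(prop-1-en-2-yl)-1,3,2-dioxaborolane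
Product: 19 O29-silyl ether of the target
Conditions: Rh(acac)(C2H4)2 (5 mol%), (R)-BINAP (6 mol%), 18 (3 equiv), K3PO4 (0.5 equiv), 1,4-dioxane/H2O (10:1), 50 °C
Reagents that add atoms: none
Why: Hayashi–Miyaura rhodium-catalysed asymmetric 1,4-addition puts the isopropenyl group on C4 under ligand control (the usual quadrant model has (S)-BINAP attacking the 2-si face of an E-enoate, which would give 4R here, hence (R)-BINAP for 4S), and 1,6-addition is blocked by the fully substituted C10 and the ring carbon C11.

**Step 10**
Reactants: 19 O29-silyl ether of the target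
Product: 20 CNP0148106.2 (target)
Conditions: HF·pyridine, THF, 0 → 23 °C
Reagents that add atoms: none
Why: Fluoride-driven desilylation frees the C28 hydroxyl without touching the lactones, the methyl ester or the tertiary alcohol.

**Compound list**
1 | (S)-2-(2,2-dimethyl-5-oxo-1,3-dioxolan-4-yl)acetic acid (L-malic acid acetonide) | OC(=O)C[C@@H]1OC(C)(C)OC1=O | starting material
2 | methyl 2-[(4S)-2,2-dimethyl-5-oxo-1,3-dioxolan-4-yl]acetate | COC(=O)C[C@@H]1OC(C)(C)OC1=O | intermediate
3 | vinylmagnesium bromide | C=C[Mg]Br | starting material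
4 | methyl (3S)-3-hydroxy-4-oxohex-5-enoate | C=CC(=O)[C@H](CC(=O)OC)O | intermediate
5 | methyl (3S)-3-[(tert-butyldimethylsilyl)oxy]-4-oxohex-5-enoate | C=CC(=O)[C@H](CC(=O)OC)O[Si](C)(C)C(C)(C)C | intermediate
6 | methyl but-3-enoate | C=CCC(=O)OC | starting material
7 | dimethyl (3E,6S)-6-[(tert-butyldimethylsilyl)oxy]-5-oxooct-3-enedioate | COC(=O)C/C=C/C(=O)[C@H](CC(=O)OC)O[Si](C)(C)C(C)(C)C | intermediate
8 | rac-4-hydroxycyclopent-2-en-1-one | OC1CC(=O)C=C1 | starting material
9 | rac-tert-butyl (4-oxocyclopent-2-en-1-yl) carbonate | CC(C)(C)OC(=O)OC1CC(=O)C=C1 | intermediate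
10 | prop-2-ynoic acid (propiolic acid) | C#CC(=O)O | starting material
11 | (1R)-4-oxocyclopent-2-en-1-yl prop-2-ynoate | C#CC(=O)O[C@@H]1CC(=O)C=C1 | intermediate
12 | 1-methyl 7-[(1R)-4-oxocyclopent-2-en-1-yl] (2E,5E)-4-{(2S)-2-[(tert-butyldimethylsilyl)oxy]-4-methoxy-4-oxobutanoyl}hepta-2,5-dienedioate (C10 epimers, labile) | COC(=O)/C=C/C(/C=C/C(=O)O[C@@H]1CC(=O)C=C1)C(=O)[C@H](CC(=O)OC)O[Si](C)(C)C(C)(C)C | intermediate
13 | bicyclic Michael adduct: cis-fused γ-lactone/cyclopentanone (16R, H16, H22 and H12 syn) carrying on C12 the (Z)-C11=C10 dienone chain; C10 bears the (E)-CH=CH–CO2Me arm and the C23 ketone with the (28S)-CH(OTBS)CH2CO2Me group | COC(=O)/C=C/C(=C/[C@@H]1C(=O)O[C@@H]2CC(=O)C[C@H]12)C(=O)[C@H](CC(=O)OC)O[Si](C)(C)C(C)(C)C | intermediate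
14 | tricyclic aldol: ring A closed by C21–C23, all-cis ring fusion (H12, H22, H21 syn), C23 tertiary alcohol with O24 syn to C18, C18 ketone, C25 methyl ester still open, (28S)-OTBS | COC(=O)/C=C/C1=C[C@@H]2C(=O)O[C@@H]3CC(=O)[C@@H]([C@H]23)[C@@]1(O)[C@H](CC(=O)OC)O[Si](C)(C)C(C)(C)C | intermediate
15 | spiro-bis-lactone ketone: 14 after lactonisation of O24 onto C25; C18 ketone, (E)-methyl acrylate arm on C10, (28S)-OTBS | COC(=O)/C=C/C1=C[C@@H]2C(=O)O[C@@H]3CC(=O)[C@@H]([C@H]23)[C@]12OC(=O)C[C@@H]2O[Si](C)(C)C(C)(C)C | intermediate
16 | methylmagnesium bromide | C[Mg]Br | starting material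
17 | C18 tertiary alcohol of 15 (Me19 on the face of H21 and H22, O20 syn to C23) | COC(=O)/C=C/C1=C[C@@H]2C(=O)O[C@@H]3C[C@](C)(O)[C@@H]([C@H]23)[C@]12OC(=O)C[C@@H]2O[Si](C)(C)C(C)(C)C | intermediate
18 | 4,4,5,5-tetramethyl-2-(prop-1-en-2-yl)-1,3,2-dioxaborolane | CC(=C)B1OC(C)(C)C(C)(C)O1 | starting material
19 | O29-tert-butyldimethylsilyl ether of the target (4S side chain in place) | C=C(C)[C@H](CC(=O)OC)C1=C[C@@H]2C(=O)O[C@@H]3C[C@](C)(O)[C@@H]([C@H]23)[C@]12OC(=O)C[C@@H]2O[Si](C)(C)C(C)(C)C | intermediate
20 | CNP0148106.2: methyl (3S)-4-methyl-3-(tricyclic bis-lactone core)pent-4-enoate, configuration as in the given SMILES | C=C(C)[C@H](CC(=O)OC)C1=C[C@@H]2C(=O)O[C@@H]3C[C@](C)(O)[C@@H]([C@H]23)[C@]12OC(=O)C[C@@H]2O | target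

**Step count**
Total: 10 steps. Longest linear sequence: 8 steps (1–4, then 7–10); steps 5–6 form the second branch.

**Three steps most likely to fail**

Step 6 (the proposed new reaction). The π-allyl complexes may not equilibrate fast enough, so that only a kinetic resolution runs (yield capped at 50%), and the propiolate product could re-ionise and lose ee. The fallback uses known chemistry, sets out from 10 and comes back at 11: propiolic acid 10 is esterified with commercial, resolved (4R)-4-hydroxycyclopent-2-en-1-one F1 using DCC in CH2Cl2 at −20 °C without DMAP (to keep amines away from the ynoate). C16 then comes from the chiral pool and not from catalysis.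

Step 7 (the cascade). The dienolate of 7 may attack through C5 instead of C10, the C18 enolate may add to the acrylate arm (double Michael) instead of the C23 ketone, or base may expel the 4-acyloxy group from the cyclopentenone. The fallback sets out from 7 and 11 and comes back at 15, replacing the anionic ring closure by a neutral cycloaddition. Compound 12 is made on purpose (DBU cat., CH2Cl2, −20 °C, then acid quench) and its acidic C10–H is silylated (Et3SiOTf, Et3N, −78 °C) to the triethylsilyl trienol ether F2. F2 is heated in toluene (130 °C, BHT) for an ester-tethered intramolecular Diels–Alder reaction (endo, silyloxy group outside), which forms the C12–C22 and C21–C23 bonds together and gives the tertiary silyl ether F3. Buffered HF·pyridine (THF, 0 °C) removes the triethylsilyl group in the presence of the TBS ether, and the freed alcohol 14 lactonises to 15.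

Step 9 (late 1,4-addition). The 2-substituted alkenylboron reagent may be too slow on the hindered dienoate, the face selectivity may be poor, or the basic aqueous medium may open a lactone. The fallback sets out from 15 and comes back at 19, reversing the order of the last two C–C bond formations and giving up catalyst control. Isopropenylmagnesium bromide with CuBr·SMe2 and Me3SiCl (THF, −78 °C) adds to the dienoate of ketone 15 under substrate control to give the keto ester F4, with the C4 epimers separated if needed. The organocerium addition of step 8 then converts F4 into 19.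

**Further compounds**
F1 | step 6 | (4R)-4-hydroxycyclopent-2-en-1-one | O[C@@H]1CC(=O)C=C1
F2 | step 7 | triethylsilyl trienol ether of 12 (C23=C10 enol ether, silyloxy group trans to the cyclopentenyl ester arm) | COC(=O)/C=C/C(/C=C/C(=O)O[C@@H]1CC(=O)C=C1)=C(\O[Si](CC)(CC)CC)[C@H](CC(=O)OC)O[Si](C)(C)C(C)(C)C
F3 | step 7 | O24-triethylsilyl ether of 14 | COC(=O)/C=C/C1=C[C@@H]2C(=O)O[C@@H]3CC(=O)[C@@H]([C@H]23)[C@@]1(O[Si](CC)(CC)CC)[C@H](CC(=O)OC)O[Si](C)(C)C(C)(C)C
F4 | step 9 | C18 ketone analogue of 19 (15 carrying the complete 4S side chain) | C=C(C)[C@H](CC(=O)OC)C1=C[C@@H]2C(=O)O[C@@H]3CC(=O)[C@@H]([C@H]23)[C@]12OC(=O)C[C@@H]2O[Si](C)(C)C(C)(C)C
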